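## Retrosynthetic overview

Numbering (daucane): C1 = ring-fusion carbon with CH3 (C15); C2, C3 = CH2; C4 = carbinol carbon with isopropyl; C5 = ring-fusion CH; C6 = acyloxy carbon; C7 = CH2; C8 = methyl carbinol carbon; C9=C10 = ring alkene. β = face of the C1 methyl.

1. The vanillate is attached last to triol 20 at its only secondary hydroxyl; the C6 carbinol comes from a 6-ketone by hydroxyl-directed hydride delivery.
2. Both rings are made in one operation from an acyclic chain: an intramolecular (4+3) cycloaddition of an epoxy enol silane (C5–C6–C7, oxirane C4–C5) with a tethered silyl dienol ether (C8=C9–C10=C1). The C1–C5 bond closes the cyclopentane and leads; the C7–C8 bond closes the cycloheptenone.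
3. Enabling feature: the seven-membered ring is a cyclohept-4-enone retron (C6 oxygen between C5 and C7; cis C9=C10 between oxygenated C8 and quaternary C1), and the C4 tertiary carbinol β to C6 is the trace of an oxirane on the three-carbon tether C2–C3–C4.
4. The acyclic precursor comes from epoxy diketone 16, made by Negishi coupling of vinyl iodide 5 with alkylzinc 12 and a 1,3-allylic-strain-controlled directed epoxidation.
5. Fragment 5 comes from 3-methylbut-1-yne (transfer hydrogenation, trans-hydroalumination/iodination); fragment 11 from a butynyl silyl ether (Zr-catalysed carboalumination, oxirane opening).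

Key step: step 12

Remarks: 6 and 21 are taken as purchased. The configuration of oxirane 7 does not reach the target (its carbinol becomes the C8 carbonyl); (R) is chosen only to keep intermediates single isomers.

## Route

Step 1
Reactants: 1 3-methylbut-1-yne; 2 N-methoxy-N-methylacetamide
Product: 3 5-methylhex-3-yn-2-one
Conditions: n-BuLi, THF, −78 °C; then 2, −78 to 0 °C
Reagents that add atoms: none
Why: Acylation of a lithium acetylide with a Weinreb amide stops at the ketone because the tetrahedral chelate survives until work-up.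

Step 2
Reactants: 3 5-methylhex-3-yn-2-one
Product: 4 (S)-5-methylhex-3-yn-2-ol
Conditions: RuCl[(S,S)-TsDPEN](p-cymene) (1 mol %), cat. KOH, i-PrOH, rt
Reagents that add atoms: none
Why: Noyori asymmetric transfer hydrogenation of an alkynyl methyl ketone; the (S,S) catalyst should differentiate alkynyl from methyl and give the (S)-carbinol without touching the alkyne.

Step 3
Reactants: 4 (S)-5-methylhex-3-yn-2-ol
Product: 5 (2S,3Z)-4-iodo-5-methylhex-3-en-2-ol
Conditions: Red-Al, THF, 0 °C to rt; then I2, −78 to 0 °C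
Reagents that add atoms: iodine, II
Why: Alkoxide-directed trans-hydroalumination places aluminium on the distal alkyne carbon cis to the carbinol carbon (five-membered oxa-aluminacycle), and iodinolysis with retention should give the (Z)-iodide; the carbinol centre is not touched.

Step 4
Reactants: 6 tert-butyl(but-3-yn-1-yloxy)dimethylsilane; 7 (R)-2-methyloxirane
Product: 9 (3E,6R)-3-methylhept-3-ene-1,6-diol, via mono-TBS ether 8 (not isolated)
Conditions: AlMe3, Cp2ZrCl2 (20 mol %), CH2Cl2, 0 °C to rt, excess AlMe3 removed in vacuo; n-BuLi, hexane/THF, −78 °C; then 7, −78 to 0 °C; then aq. HCl, THF, rt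
Reagents that add atoms: trimethylaluminium, C[Al](C)C
Why: Negishi Zr-catalysed syn-carboalumination gives the (E)-2-methylalkenylalane, whose lithium alanate opens the oxirane at CH2 with retention of alkene geometry and of the oxirane stereocentre; the acidic work-up removes the primary silyl ether.

Step 5
Reactants: 9 (3E,6R)-3-methylhept-3-ene-1,6-diol
Product: 10 (2R,4E)-7-iodo-5-methylhept-4-en-2-ol
Conditions: I2, PPh3, imidazole, CH2Cl2, 0 °C
Reagents that add atoms: iodine, II
Why: Appel-type iodination is selective for the primary over the secondary hydroxyl on steric grounds.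

Step 6
Reactants: 10 (2R,4E)-7-iodo-5-methylhept-4-en-2-ol
Product: 11 tert-butyl{[(2R,4E)-7-iodo-5-methylhept-4-en-2-yl]oxy}dimethylsilane
Conditions: TBSOTf, 2,6-lutidine, CH2Cl2, −78 °C
Reagents that add atoms: tert-butyldimethylsilyl triflate, CC(C)(C)[Si](C)(C)OS(=O)(=O)C(F)(F)F
Why: Silylation of the secondary alcohol with a silyl triflate is fast at low temperature and leaves the primary iodide alone.

Step 7
Reactants: 11 tert-butyl{[(2R,4E)-7-iodo-5-methylhept-4-en-2-yl]oxy}dimethylsilane; 5 (2S,3Z)-4-iodo-5-methylhex-3-en-2-ol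
Product: 13 (2S,3E,7E,10R)-10-[(tert-butyldimethylsilyl)oxy]-7-methyl-4-(propan-2-yl)undeca-3,7-dien-2-ol, via alkylzinc iodide 12 (not isolated)
Conditions: Zn dust (activated), LiCl, THF, 40 °C; then 5, Pd(OAc)2 (3 mol %), SPhos (6 mol %), THF, rt
Reagents that add atoms: zinc, [Zn] (retained only in 12)
Why: LiCl-mediated zinc insertion into the primary iodide followed by Pd/SPhos Negishi sp3–sp2 coupling should proceed with retention at the vinyl iodide and tolerate the free hydroxyl, so the chain ends up cis to the carbinol carbon.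

Step 8
Reactants: 13 (2S,3E,7E,10R)-10-[(tert-butyldimethylsilyl)oxy]-7-methyl-4-(propan-2-yl)undeca-3,7-dien-2-ol
Product: 14 (1S)-1-[(2R,3R)-3-{(3E,6R)-6-[(tert-butyldimethylsilyl)oxy]-3-methylhept-3-en-1-yl}-3-(propan-2-yl)oxiran-2-yl]ethan-1-ol
Conditions: Ti(OiPr)4 (20 mol %), t-BuOOH (decane), 4 Å MS, CH2Cl2, −20 °C
Reagents that add atoms: tert-butyl hydroperoxide, CC(C)(C)OO
Why: Titanium-alkoxide-directed epoxidation is chemoselective for the allylic alcohol over the remote alkene, and 1,3-allylic strain with the cis CH2 group holds the carbinol H in the alkene plane so that oxygen should be delivered syn to OH (threo), setting both oxirane carbons from the (S)-carbinol.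

Step 9
Reactants: 14 (1S)-1-[(2R,3R)-3-{(3E,6R)-6-[(tert-butyldimethylsilyl)oxy]-3-methylhept-3-en-1-yl}-3-(propan-2-yl)oxiran-2-yl]ethan-1-ol
Product: 15 (1S)-1-[(2R,3R)-3-[(3E,6R)-6-hydroxy-3-methylhept-3-en-1-yl]-3-(propan-2-yl)oxiran-2-yl]ethan-1-ol
Conditions: TBAF, THF, 0 °C to rt
Reagents that add atoms: none
Why: Fluoride-mediated desilylation of the secondary silyl ether; the trisubstituted epoxy alcohol should tolerate TBAF at this temperature.

Step 10
Reactants: 15 (1S)-1-[(2R,3R)-3-[(3E,6R)-6-hydroxy-3-methylhept-3-en-1-yl]-3-(propan-2-yl)oxiran-2-yl]ethan-1-ol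
Product: 16 1-[(2S,3R)-3-[(3E)-3-methyl-6-oxohept-3-en-1-yl]-3-(propan-2-yl)oxiran-2-yl]ethan-1-one
Conditions: Dess–Martin periodinane, pyridine, CH2Cl2, 0 °C to rt
Reagents that add atoms: none
Why: Buffered Dess–Martin oxidation converts both secondary alcohols to methyl ketones under non-basic conditions that should neither open the oxirane nor move the β,γ-alkene into conjugation; the two carbinol control centres are erased as planned.

Step 11
Reactants: 16 1-[(2S,3R)-3-[(3E)-3-methyl-6-oxohept-3-en-1-yl]-3-(propan-2-yl)oxiran-2-yl]ethan-1-one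
Product: 17 triethyl{[(2Z,4E)-5-methyl-7-{(2R,3S)-2-(propan-2-yl)-3-[1-(triethylsilyloxy)ethenyl]oxiran-2-yl}hepta-2,4-dien-2-yl]oxy}silane
Conditions: TESOTf (2.5 equiv), Et3N (4 equiv), CH2Cl2, −78 to 0 °C; filtration through Et3N-deactivated silica
Reagents that add atoms: triethylsilyl triflate, CC[Si](CC)(CC)OS(=O)(=O)C(F)(F)F
Why: Soft enolisation gives the terminal enol silane of the oxiranyl methyl ketone (only the CH3 is enolisable) and, from the skipped enone, the conjugated dienol ether by loss of the doubly activated C9–H, with the (Z)-enol ether (OSi cis to the vinyl carbon) expected to predominate on 1,3-allylic strain grounds; the C1=C10 geometry is untouched.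

Step 12
Reactants: 17 triethyl{[(2Z,4E)-5-methyl-7-{(2R,3S)-2-(propan-2-yl)-3-[1-(triethylsilyloxy)ethenyl]oxiran-2-yl}hepta-2,4-dien-2-yl]oxy}silane
Product: 18 4β,8β-bis(triethylsilyloxy)dauc-9-en-6-one (trans-fused, 5α-H, 1β-CH3)
Conditions: TESOTf (10 mol %), CH2Cl2, −78 °C; Et3N quench
Reagents that add atoms: none
Why: Proposed new method: TESOTf silylates the oxirane oxygen, the γ-carbon C1 of the tethered silyl dienol ether displaces the C5–O bond from the rear (5-exo-tet, SN2-like, C5 being the terminus of an incipient 2-siloxyallyl cation), and the enol silane terminus C7 then adds to the oxocarbenium carbon C8 (7-exo-trig, Mukaiyama-aldol-like), an asynchronous (4+3) cycloaddition that is polarity-matched at both bonds and turns over by silyl transfer from the C6 oxocarbenium to the next oxirane. The closest known reaction type is the silyl-triflate-catalysed intramolecular (4+3) cycloaddition of epoxy enol silanes with tethered furans and 1,3-dienes, known to transfer the oxirane configuration; new here is an acyclic, fully substituted 1-siloxy diene as the four-carbon partner. C5 is set by inversion at the oxirane carbon (H5 trans to the C4 oxygen, which is carried over unchanged); C1 by the E geometry of C1=C10 together with an extended approach that keeps the siloxyvinyl group anti to the dienyl arm on the forming cyclopentane bond (trans fusion); C8 by suprafacial addition across the cisoid diene with the Z enol ether, which puts the C8 oxygen and the C1 methyl on the same face. The step needs C5–O rather than C4–O cleavage (secured by allyl-cation stabilisation at C5 and the five-membered tether), (4+3) rather than (3+2) closure (secured by the charge at oxocarbenium carbon C8) and trans rather than cis ring fusion, which is the least secure point because the inside C1 methyl penalises the extended approach.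

Step 13
Reactants: 18 4β,8β-bis(triethylsilyloxy)dauc-9-en-6-one
Product: 19 4β,8β-dihydroxydauc-9-en-6-one
Conditions: HF·pyridine, pyridine/THF, 0 °C
Reagents that add atoms: none
Why: Buffered HF cleaves both tertiary triethylsilyl ethers while avoiding basic fluoride, which could trigger retro-aldol opening of the two β-hydroxy ketone units.

Step 14
Reactants: 19 4β,8β-dihydroxydauc-9-en-6-one
Product: 20 dauc-9-ene-4β,6α,8β-triol
Conditions: Me4NBH(OAc)3, AcOH/MeCN, −20 °C
Reagents that add atoms: none
Why: Evans–Saksena-type intramolecular hydride delivery from an alkoxyborohydride formed at the β-oriented C4 (or C8) hydroxyl should attack the C6 carbonyl from the β face and give the 6α (1,3-anti) alcohol.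

Step 15
Reactants: 20 dauc-9-ene-4β,6α,8β-triol; 21 4-acetoxy-3-methoxybenzoic acid
Product: 22 4β,8β-dihydroxydauc-9-en-6α-yl 4-acetoxy-3-methoxybenzoate
Conditions: DCC, DMAP, CH2Cl2, rt
Reagents that add atoms: none
Why: Steglich esterification acylates the only secondary hydroxyl; the two tertiary alcohols should not react.

Step 16
Reactants: 22 4β,8β-dihydroxydauc-9-en-6α-yl 4-acetoxy-3-methoxybenzoate
Product: 23 4β,8β-dihydroxydauc-9-en-6α-yl 4-hydroxy-3-methoxybenzoate (target)
Conditions: pyrrolidine, CH2Cl2, 0 °C to rt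
Reagents that add atoms: none
Why: Aminolysis of the phenolic acetate is much faster than attack on the hindered secondary benzoate, so the phenol is released without ester loss.

## Compound list

1 | 3-methylbut-1-yne | CC(C)C#C | starting material
2 | N-methoxy-N-methylacetamide | CC(=O)N(C)OC | starting material
3 | 5-methylhex-3-yn-2-one | CC(=O)C#CC(C)C | intermediate
4 | (S)-5-methylhex-3-yn-2-ol | C[C@H](O)C#CC(C)C | intermediate
5 | (2S,3Z)-4-iodo-5-methylhex-3-en-2-ol | C[C@H](O)/C=C(\I)C(C)C | intermediate
6 | tert-butyl(but-3-yn-1-yloxy)dimethylsilane | C#CCCO[Si](C)(C)C(C)(C)C | starting material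
7 | (R)-2-methyloxirane | C[C@@H]1CO1 | starting material
8 | (2R,4E)-7-[(tert-butyldimethylsilyl)oxy]-5-methylhept-4-en-2-ol | C[C@@H](O)C/C=C(\C)CCO[Si](C)(C)C(C)(C)C | intermediate
9 | (3E,6R)-3-methylhept-3-ene-1,6-diol | C[C@@H](O)C/C=C(\C)CCO | intermediate
10 | (2R,4E)-7-iodo-5-methylhept-4-en-2-ol | C[C@@H](O)C/C=C(\C)CCI | intermediate
11 | tert-butyl{[(2R,4E)-7-iodo-5-methylhept-4-en-2-yl]oxy}dimethylsilane | C[C@@H](O[Si](C)(C)C(C)(C)C)C/C=C(\C)CCI | intermediate
12 | {(3E,6R)-6-[(tert-butyldimethylsilyl)oxy]-3-methylhept-3-en-1-yl}zinc iodide | C[C@@H](O[Si](C)(C)C(C)(C)C)C/C=C(\C)CC[Zn]I | intermediate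
13 | (2S,3E,7E,10R)-10-[(tert-butyldimethylsilyl)oxy]-7-methyl-4-(propan-2-yl)undeca-3,7-dien-2-ol | C[C@@H](O[Si](C)(C)C(C)(C)C)C/C=C(\C)CC/C(C(C)C)=C\[C@@H](O)C | intermediate
14 | (1S)-1-[(2R,3R)-3-{(3E,6R)-6-[(tert-butyldimethylsilyl)oxy]-3-methylhept-3-en-1-yl}-3-(propan-2-yl)oxiran-2-yl]ethan-1-ol | C[C@@H](O[Si](C)(C)C(C)(C)C)C/C=C(\C)CC[C@]1(C(C)C)O[C@@H]1[C@@H](O)C | intermediate
15 | (1S)-1-[(2R,3R)-3-[(3E,6R)-6-hydroxy-3-methylhept-3-en-1-yl]-3-(propan-2-yl)oxiran-2-yl]ethan-1-ol | C[C@@H](O)C/C=C(\C)CC[C@]1(C(C)C)O[C@@H]1[C@@H](O)C | intermediate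
16 | 1-[(2S,3R)-3-[(3E)-3-methyl-6-oxohept-3-en-1-yl]-3-(propan-2-yl)oxiran-2-yl]ethan-1-one | CC(=O)C/C=C(\C)CC[C@]1(C(C)C)O[C@@H]1C(C)=O | intermediate
17 | triethyl{[(2Z,4E)-5-methyl-7-{(2R,3S)-2-(propan-2-yl)-3-[1-(triethylsilyloxy)ethenyl]oxiran-2-yl}hepta-2,4-dien-2-yl]oxy}silane | C/C(O[Si](CC)(CC)CC)=C/C=C(\C)CC[C@]1(C(C)C)O[C@@H]1C(=C)O[Si](CC)(CC)CC | intermediate
18 | 4β,8β-bis(triethylsilyloxy)dauc-9-en-6-one | O=C1C[C@](C)(O[Si](CC)(CC)CC)C=C[C@@]2(C)CC[C@@](O[Si](CC)(CC)CC)(C(C)C)[C@H]12 | intermediate
19 | 4β,8β-dihydroxydauc-9-en-6-one | O=C1C[C@](C)(O)C=C[C@@]2(C)CC[C@@](O)(C(C)C)[C@H]12 | intermediate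
20 | dauc-9-ene-4β,6α,8β-triol | O[C@H]1C[C@](C)(O)C=C[C@@]2(C)CC[C@@](O)(C(C)C)[C@H]12 | intermediate
21 | 4-acetoxy-3-methoxybenzoic acid | COc1cc(C(=O)O)ccc1OC(C)=O | starting material
22 | 4β,8β-dihydroxydauc-9-en-6α-yl 4-acetoxy-3-methoxybenzoate | COc1cc(C(=O)O[C@H]2C[C@](C)(O)C=C[C@@]3(C)CC[C@@](O)(C(C)C)[C@H]23)ccc1OC(C)=O | intermediate
23 | 4β,8β-dihydroxydauc-9-en-6α-yl 4-hydroxy-3-methoxybenzoate | COc1cc(C(=O)O[C@H]2C[C@](C)(O)C=C[C@@]3(C)CC[C@@](O)(C(C)C)[C@H]23)ccc1O | target

## Step count and risks

Total steps: 16. Longest linear sequence: 13 (steps 4–16 from 6; equally steps 1–3 and 7–16 from 1).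

**Step 12 (Proposed new method).** The two bond formations may decouple: after the C1–C5 bond forms, the enol silane may close on C10 ((3+2) mode) or the oxocarbenium may lose silicon before the seven-membered ring closes. The oxirane may also ionise at the tertiary carbon C4 and rearrange, and facial selection at the diene may favour the cis-fused isomer.

Fallback, with the hydrocarbon-diene substrate class for which this cycloaddition is established; it sets out from 6 (and uses 5) and comes back at 20. It removes the first two failure processes; facial selectivity would still have to be judged on the cycloadduct.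
- Alkyne 6 is carboaluminated as in step 4 and the alkenylalane is cross-coupled with (E)-1-bromopropene (Pd(PPh3)4, ZnCl2) to give the dienyl silyl ether F1.
- TBAF gives the dienol F2, and PPh3/I2/imidazole the dienyl iodide F3.
- Zinc insertion and Pd/SPhos coupling with 5 as in step 7 give the trienol F4.
- Ti(OiPr)4/t-BuOOH epoxidation of the allylic alcohol gives the epoxy alcohol F5, Dess–Martin oxidation the epoxy ketone F6, and TESOTf/Et3N the epoxy enol silane F7.
- TESOTf-catalysed (4+3) cycloaddition should give the 8α-methyl-8β-H ketone F8 (the E,E diene puts H8 and the C1 methyl on the same face).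
- HF·pyridine gives the hydroxy ketone F9 and Me4NBH(OAc)3 the diol F10.
- SeO2 (cat.)/t-BuOOH hydroxylation of the only allylic C–H (C8–H), an ene/[2,3] sequence with net retention, then gives triol 20.

**Step 7.** Slow oxidative addition and transmetalation at the α-branched vinyl iodide, protonation of the zinc reagent by the free hydroxyl, or β-hydride elimination may erode the coupling.

Fallback, setting out from 11 and 1 and coming back at 13: iodide 11 is converted to the Grignard reagent and then the alkylcopper (Mg; CuBr·SMe2, Et2O, −45 °C). Syn-carbocupration of alkyne 1, followed by Pd-catalysed acylation of the alkenylcopper with acetyl chloride, gives the (E)-enone F11 with the chain cis to the acetyl group. (R)-Me-CBS/BH3·SMe2 reduction then gives the (S)-allylic alcohol 13.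

**Step 14.** Ligand exchange at the two tertiary hydroxyls may be too slow, so that hydride is delivered undirected from the less hindered α face and the 6β-alcohol forms.

Fallback, setting out from 19 and coming back at 22: L-Selectride (THF, −78 °C) is used deliberately to give the 6β-epimeric triol F12. Mitsunobu esterification with acid 21 (PPh3, DIAD, toluene) then inverts C6 and gives ester 22 directly.

## Further compounds

F1 | step 12 | tert-butyl{[(3E,5E)-3-methylhepta-3,5-dien-1-yl]oxy}dimethylsilane | C/C=C/C=C(\C)CCO[Si](C)(C)C(C)(C)C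
F2 | step 12 | (3E,5E)-3-methylhepta-3,5-dien-1-ol | C/C=C/C=C(\C)CCO
F3 | step 12 | (2E,4E)-7-iodo-5-methylhepta-2,4-diene | C/C=C/C=C(\C)CCI
F4 | step 12 | (2S,3E,7E,9E)-7-methyl-4-(propan-2-yl)undeca-3,7,9-trien-2-ol | C/C=C/C=C(\C)CC/C(C(C)C)=C\[C@@H](O)C
F5 | step 12 | (1S)-1-{(2R,3R)-3-[(3E,5E)-3-methylhepta-3,5-dien-1-yl]-3-(propan-2-yl)oxiran-2-yl}ethan-1-ol | C/C=C/C=C(\C)CC[C@]1(C(C)C)O[C@@H]1[C@@H](O)C
F6 | step 12 | 1-{(2S,3R)-3-[(3E,5E)-3-methylhepta-3,5-dien-1-yl]-3-(propan-2-yl)oxiran-2-yl}ethan-1-one | C/C=C/C=C(\C)CC[C@]1(C(C)C)O[C@@H]1C(C)=O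
F7 | step 12 | triethyl[(1-{(2S,3R)-3-[(3E,5E)-3-methylhepta-3,5-dien-1-yl]-3-(propan-2-yl)oxiran-2-yl}ethenyl)oxy]silane | C/C=C/C=C(\C)CC[C@]1(C(C)C)O[C@@H]1C(=C)O[Si](CC)(CC)CC
F8 | step 12 | 4β-(triethylsilyloxy)dauc-9-en-6-one (8α-CH3, 8β-H) | O=C1C[C@@H](C)C=C[C@@]2(C)CC[C@@](O[Si](CC)(CC)CC)(C(C)C)[C@H]12
F9 | step 12 | 4β-hydroxydauc-9-en-6-one (8α-CH3, 8β-H) | O=C1C[C@@H](C)C=C[C@@]2(C)CC[C@@](O)(C(C)C)[C@H]12
F10 | step 12 | dauc-9-ene-4β,6α-diol (8α-CH3, 8β-H) | O[C@H]1C[C@@H](C)C=C[C@@]2(C)CC[C@@](O)(C(C)C)[C@H]12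
F11 | step 7 | (3E,7E,10R)-10-[(tert-butyldimethylsilyl)oxy]-7-methyl-4-(propan-2-yl)undeca-3,7-dien-2-one | C[C@@H](O[Si](C)(C)C(C)(C)C)C/C=C(\C)CC/C(C(C)C)=C\C(C)=O
F12 | step 14 | dauc-9-ene-4β,6β,8β-triol | O[C@@H]1C[C@](C)(O)C=C[C@@]2(C)CC[C@@](O)(C(C)C)[C@H]12
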